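**On the bench.** At early times substrate gave target, and the target then leaked into its isomer, so I reckoned the fraction of target left and not the fraction made. These are the flasks I handed over:

| setting | zeta | gamma | epsilon | beta |
|---|---|---|---|---|
| substrate | 0.18 M | 0.18 M | 0.18 M | 0.18 M |
| reagent | 0.720 M | 0.720 M | 0.720 M | 0.720 M |
| free catalyst | 0.13 mM | 0.13 mM | 0.13 mM | 0.13 mM |
| temperature | 20 °C | 35 °C |  | 5 °C |
| time | 2.0 h | 2.0 h | 2.0 h | 2.0 h |
| remark |  |  | at 35 °C until 40 min, from then on at 5 °C |  |

    substrate + free catalyst → catalyst intermediate A (k1 = 41 M⁻¹ s⁻¹, Ea1 = 37.0 kJ mol⁻¹)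
    catalyst intermediate A ⇌ catalyst intermediate B (K2 = 9.8, k2 = 0.48 s⁻¹, Ea2 = 65.0 kJ mol⁻¹, ΔH2 = −81.0 kJ mol⁻¹)
    reagent + catalyst intermediate B → catalyst intermediate C (k3 = 0.58 M⁻¹ s⁻¹, Ea3 = 51.0 kJ mol⁻¹)
    catalyst intermediate C → free catalyst + target (k4 = 3.4 s⁻¹, Ea4 = 64.0 kJ mol⁻¹)
    target ⇌ isomer of the product (K5 = 9.6, k5 = 2.7 × 10⁻⁴ s⁻¹, Ea5 = 95.0 kJ mol⁻¹, ΔH5 = −7.00 kJ mol⁻¹)
    (constants at 5 °C)

- all constants are for 5 °C and move with temperature by the activation energies and enthalpies

- the best flask by amount of target, in percent of the substrate charged; "all alike" if 1.5 percentage points covers them all (zeta / gamma / epsilon / beta / all alike)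
- amount of target at the end, in percent of the substrate charged, zeta
- amount of target at the end, in percent of the substrate charged, gamma
- amount of target at the end, in percent of the substrate charged, epsilon
- amount of target at the end, in percent of the substrate charged, beta

**The floor.** Left alone, target sinks to its equilibrium share of the product, 1/(1+K), with K the isomerisation constant. I made that 9.43% at 5 °C and 12.3% at 35 °C.

**The clock.** At 5 °C the isomerisation ran on a clock of 0.932 h. This τ, the inverse of the forward plus reverse rate constants, is the relaxation time: after a time t, the excess of target over its share keeps the fraction exp(−t/τ). At 35 °C I made it 0.993 min, far shorter than the run, so I expected gamma to sit on its floor.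

**Expected in beta.** I assumed that beta's substrate fed in steadily and was used up exactly at 2.0 h. The excess in the target made at each moment then keeps its own exp(−t/τ), and the average of that fraction over the run is 0.411. So I expected beta to hold 46.7% of target.

**Hands off.** Keep beta cold and stop it at 2.0 h, because its τ is much longer than the hot one, and the excess goes on shrinking with time.

**The forecast.** The forecast chose beta, with 10.8% for zeta, 12.3% for gamma, 10.1% for epsilon and 40.5% for beta, holding that “isomerisation is slow enough (time scale about an hour) to lag behind”. Its beta stands below mine by 6.2 percentage points; its words take about 90 percent of the substrate as consumed, and mine took the whole charge.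

**The result.** Beta held 40.8% of target, more than any other flask, at a conversion of 90.8%. Zeta held 10.8% and gamma 12.3%. Epsilon was cooled at 40 min with target at 12.4% and substrate at 0.0101%; with the cold τ I reckoned that the fraction 0.239 of its excess over 9.43% stayed to the end, which gives 10.1%. Epsilon stood at 10.1%, and a charge of free catalyst lowered to 0.0952 mM moved that figure by 5 points.

All constants are made up; the flask was simulated.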